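## Structural features

The target is a flavonol: a benzo ring (ring A) is fused through C4a–C8a to a 4-pyranone (ring C), which carries the 4-hydroxy-3-methoxyphenyl ring B at C2 and an enolic hydroxyl at C3. Ring A bears three different oxygen functions in a fixed order: C5–OH (hydrogen-bonded to the C4 carbonyl), C6–H, C7–O-prenyl and C8–OMe next to the ring oxygen O1. There is no stereocentre and no stereogenic double bond, so the problem is one of regiochemistry and chemoselectivity only. The fragile groups are the aryl prenyl ether (lost or cyclised by strong acids, Lewis acids, hydrogenolysis and electrophilic oxidants), the 3-hydroxy-enone (air-sensitive in base) and the free phenols. The real difficulty is the 5,7,8-trioxygenation with three unlike substituents, which a classical chromone synthesis would have to draw from an acetophenone with four differentiated oxygens. The key step uses the para relation of C5–OH and C8–OMe: with C4a and C8a they form a 4-methoxyphenol. Ring A can therefore be carried as a 2-hydroxy-5-methoxy-4-prenyloxyphenyl ketone in which C8a still bears hydrogen. Oxidation of that phenol to its quinone monoketal makes C8a the electrophile that accepts the side-chain enol oxygen, the future O1.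

## Logic of the disconnections

15 ⇒ 14. The two ester C–O bonds at O3 and O4′ are cut. The benzoates are needed earlier: they keep the C3 enol and the ring B phenol electron-poor and blocked while ring A is oxidised. Methanolysis removes them without acid, metal or hydrogen, so the prenyl ether is spared. The forward step must be mild and air-free.

14 ⇒ 11. The bond O1–C8a is cut, returning hydrogen to C8a and the O1 oxygen to a ketone enol. Ring A of 11 then has only three oxygens in the 1,2,4-pattern, and ring C becomes an open 1,3-diketone. The mapping aryl C1→C4a, C2→C5, C4→C7, C5→C8, C6→C8a was checked and the two structures are consistent; no correction is needed. The benzoates of 11 are kept by design, since they raise the oxidation potential of every site except ring A. The forward step demands oxidation of ring A only, and closure by the enol oxygen at C8a instead of dehydrative closure by the phenol oxygen.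

11 ⇒ 10. The C–O bond at the central carbon (future C3–O) is cut. The diketone carbon is the natural nucleophile, so the oxygen is brought in as an electrophile. A leaving group at that carbon is avoided because the neighbouring phenol would displace it. The forward step needs an oxygen electrophile that reacts with the diketonate faster than with the electron-rich phenol.

10 ⇒ 9. The C–C bond between the central methylene and the ring B carbonyl (future C2–C3) is cut. This turns a C–C bond formation into an intramolecular acyl transfer from a phenol ester. The base must leave the ring B benzoate intact.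

9 ⇒ 6 + 8. The aryl ester C–O bond is cut, dividing the molecule into the ring A ketone and the ring B acid. The forward step must acylate a hydrogen-bonded phenol.

8 ⇒ 7. The benzoate C–O bond is cut; the forward step is a simple phenol acylation in the presence of a carboxylate.

6 ⇒ 5 ⇒ 3 + 4. The O–CH3 bond and then the O–CH2 bond of the prenyl ether are cut. The forward order follows acidity: the hydroxyl para to the acetyl group reacts first, the meta hydroxyl second, and the chelated ortho hydroxyl not at all.

3 ⇒ 1. The aryl–acetyl C–C bond is cut. The acetyl group is taken from one of the three ester groups of 1 by O-to-C migration, so ring A starts from a symmetrical-looking, cheap triester.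

## Other disconnections considered

Alternative 1: The cut is O1–C2 and C3–C4 of ring C. In the forward step the salicylaldehyde A2 and the nitrostyrene A3 are condensed with an amine base; the phenoxide adds to the nitroalkene, the nitronate adds to the aldehyde, and water is lost to give the nitrochromene A1.
- In favour: two bonds and a ring are formed from two aromatic halves in one operation, and the reaction type is well established for 3-nitro-2H-chromenes. On mechanistic certainty this alternative is better than the chosen cascade, which has no direct precedent. On convergence the two plans are equal.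
- Against: A1 is at the wrong oxidation level. C2 is sp3 (a stereocentre made only to be destroyed), C4 is a CH and C3 carries nitrogen, so a nitro-to-oxygen exchange, an oxidation at C4 and a dehydrogenation must follow.
- Against: A2 is a benzaldehyde with four differentiated oxygens, so the ring A problem is moved into the starting material and not solved.
- Against: benzyl ethers cannot be removed beside a prenyl ether. The prenyl group would have to be put onto the fully deprotected polyphenol, where O3, O7 and O4′ compete.
- Comparison: the chosen plan needs only a trioxygenated ring A, installs the prenyl group early on a uniquely reactive hydroxyl and should be several steps shorter.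

Alternative 2: The cut is C7–C8 and C6–C7 of ring A, with C7 arriving as carbon monoxide. In the forward step the dienyl methoxycarbene complex A5 (pentacarbonylchromium, zerovalent chromium) is irradiated under CO; a carbonyl ligand inserts, and the dienylketene electrocyclises and tautomerises to the phenol A4.
- In favour: ring A is created with O7 as its only free hydroxyl and O8 already methylated, so alkylation with 4 would be regiochemically unambiguous. On this point the alternative is better than step 2 of the chosen route, which relies on graded acidity.
- In favour: fluoride removal of the silyl ethers is as compatible with the prenyl ether as the benzoate methanolysis (equal). Photochemical benzannulation of dienyl alkoxycarbene complexes is a known reaction type, so on precedent it is not weaker than step 8.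
- Against: A5 is a fully substituted 4-pyranone carrying a hydrolytically labile silyl enol ether and a carbene complex. Its preparation needs metalation of a pyranone next to the ring oxygen, stoichiometric toxic chromium carbonyl chemistry and a separate synthesis of the pyranone with ring B attached.
- Comparison: the route would be clearly longer than the chosen one, and the key step adds a photochemical operation under CO.

Alternative 3: The cut is C4a–C5, preceded by C8–C8a from addition of a metalated pyranone to a squarate-derived dione. In the forward step the cyclobutenone A7 is heated; 4π ring opening gives a dienylketene, whose ketene carbon closes on C4a, and tautomerisation gives the hydroquinone A6.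
- In favour: the step is thermal, reagent-free and regiospecific, and the reaction type is known for aryl- and heteroaryl-substituted hydroxycyclobutenones, so it is better precedented than step 8.
- In favour: A6 has the chelated 5-OH and the free 8-OH ready for selective O8 methylation. This is the same differentiation that the chosen plan uses, so the two are equal on that point.
- Against: A7 requires a 4-pyranone metalated at the carbon next to oxygen, a species prone to conjugate addition and ring opening, and its regioselective addition to an unsymmetrical cyclobutenedione.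
- Against: the O7 benzyl ether of A6 is not distinguishable from those at O3 and O4′. Exchanging it for prenyl means global debenzylation and an unselective prenylation, or a redesign of the protecting groups.
- Comparison: the sequence is longer than the chosen one.

Key step: step 8

Remark on the chemistry: 10 and 11 are written as diketo forms; in solution they will be mixtures with their enols and, for 11, with the cyclic hemiketal formed by the ring A phenol, which does not alter the plan.

## Route

Step 1
Reactants: 1 benzene-1,2,4-triyl triacetate (1,2,4-triacetoxybenzene)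
Product: 3 1-(2,4,5-trihydroxyphenyl)ethanone, via 4,5-diacetoxy-2-hydroxyacetophenone 2 (not isolated)
Conditions: BF3·OEt2 (as solvent), 90 °C; then H2O, 60 °C
Reagents that add atoms: none
Why: Fries rearrangement; the acylium ion should enter the one free position that is ortho to one acyloxy group and para to another, the boron chelate of the ortho-hydroxy ketone drives the transfer, and warm water hydrolyses the two remaining acetates.

Step 2
Reactants: 3 1-(2,4,5-trihydroxyphenyl)ethanone; 4 1-bromo-3-methylbut-2-ene
Product: 5 1-[2,5-dihydroxy-4-(3-methylbut-2-enyloxy)phenyl]ethanone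
Conditions: 4 (1.0 equiv), KHCO3, DMF, 40 °C, Ar
Reagents that add atoms: none
Why: Williamson ether synthesis at the most acidic phenol; the 4-OH is para to the acetyl group (a vinylogous acid), the 2-OH is chelated and the 5-OH is the least acidic, so a weak base and one equivalent of halide should alkylate O4 only.

Step 3
Reactants: 5 1-[2,5-dihydroxy-4-(3-methylbut-2-enyloxy)phenyl]ethanone
Product: 6 1-[2-hydroxy-5-methoxy-4-(3-methylbut-2-enyloxy)phenyl]ethanone
Conditions: MeI (1.1 equiv), K2CO3, acetone, rt, Ar
Reagents that add atoms: iodomethane, CI
Why: Williamson methylation of the only non-chelated phenol; the ortho hydroxyl is held in a hydrogen bond to the ketone and should react much more slowly.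

Step 4
Reactants: 7 4-hydroxy-3-methoxybenzoic acid (vanillic acid)
Product: 8 4-(benzoyloxy)-3-methoxybenzoic acid
Conditions: PhCOCl, aq. NaOH, 0 °C; then aq. HCl
Reagents that add atoms: benzoyl chloride, O=C(Cl)c1ccccc1
Why: Schotten–Baumann acylation of the phenoxide; any mixed anhydride formed at the carboxylate is hydrolysed again in the aqueous base.

Step 5
Reactants: 6 1-[2-hydroxy-5-methoxy-4-(3-methylbut-2-enyloxy)phenyl]ethanone; 8 4-(benzoyloxy)-3-methoxybenzoic acid
Product: 9 2-acetyl-4-methoxy-5-(3-methylbut-2-enyloxy)phenyl 4-(benzoyloxy)-3-methoxybenzoate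
Conditions: DCC, DMAP (cat.), CH2Cl2, 0 °C → rt
Reagents that add atoms: none
Why: Steglich esterification; the O-acylisourea is reactive enough to acylate the hydrogen-bonded phenol under neutral conditions that leave the prenyl ether and the ring B benzoate alone.

Step 6
Reactants: 9 2-acetyl-4-methoxy-5-(3-methylbut-2-enyloxy)phenyl 4-(benzoyloxy)-3-methoxybenzoate
Product: 10 4-{3-[2-hydroxy-5-methoxy-4-(3-methylbut-2-enyloxy)phenyl]-3-oxopropanoyl}-2-methoxyphenyl benzoate
Conditions: LiN(SiMe3)2 (2.5 equiv), THF, −78 → −20 °C; then AcOH
Reagents that add atoms: none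
Why: Baker–Venkataraman rearrangement; the methyl ketone enolate attacks the neighbouring ester carbonyl through a six-membered transition state and the O-to-C acyl shift is driven by formation of the stabilised diketonate, while the non-nucleophilic amide base at low temperature should spare the distal ring B benzoate.

Step 7
Reactants: 10 4-{3-[2-hydroxy-5-methoxy-4-(3-methylbut-2-enyloxy)phenyl]-3-oxopropanoyl}-2-methoxyphenyl benzoate
Product: 11 racemic 1-[2-hydroxy-5-methoxy-4-(3-methylbut-2-enyloxy)phenyl]-3-[4-(benzoyloxy)-3-methoxyphenyl]-1,3-dioxopropan-2-yl benzoate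
Conditions: (PhCO2)2 (1.05 equiv), K2CO3 (1.1 equiv), MeCN, 0 °C → rt
Reagents that add atoms: dibenzoyl peroxide, O=C(OOC(=O)c1ccccc1)c1ccccc1
Why: Electrophilic α-benzoyloxylation of a β-diketone; the diketonate carbon attacks the peroxide O–O bond and expels benzoate, and the new stereocentre is formed as the racemate and stays labile through the enol, which is of no consequence because it becomes sp2 in step 8.

Step 8
Reactants: 11 racemic 1-[2-hydroxy-5-methoxy-4-(3-methylbut-2-enyloxy)phenyl]-3-[4-(benzoyloxy)-3-methoxyphenyl]-1,3-dioxopropan-2-yl benzoate
Product: 14 2-[4-(benzoyloxy)-3-methoxyphenyl]-5-hydroxy-8-methoxy-7-(3-methylbut-2-enyloxy)-4-oxo-4H-chromen-3-yl benzoate, via quinone monoketal 12 (not isolated), via cyclised dimethyl ketal 13 (not isolated)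
Conditions: undivided cell, graphite anode, Pt cathode, LiClO4 (0.1 M), 2,6-lutidine (1 equiv), MeOH–MeCN (1:4), constant current, about 2.1 F/mol, 0 °C; then current off, AcOH, rt
Reagents that add atoms: methanol, CO (the two ketal methoxyls of 12 are equivalent, so part of the C8 methoxyl of 14 comes from the solvent)
Why: Proposed new method: two-electron anodic oxidation of the ring A 4-methoxyphenol of 11 and capture of the phenoxonium ion by methanol at C8 should give the 8,8-dimethoxy dienone 12; the closest known reaction type is the anodic conversion of para-methoxyphenols into quinone monoketals in methanol followed by conjugate addition of a nucleophile to the ketal with loss of methanol, and the new element is that the nucleophile is the tethered enol oxygen of the 2-acyloxy-1,3-diketone. In 12 the carbon C8a is the β-carbon of both the C5 dienone carbonyl and the side-chain C4 ketone, whereas the other β-carbon, C7, is deactivated as a vinylogous ester by the prenyloxy group, so the enol oxygen should add at C8a and close ring C in a 6-endo-trig oxa-Michael addition to give 13. Ionisation of the ketal and loss of the C8a proton then expel methanol and rearomatise ring A, which makes the sequence irreversible and leaves C5–OH and C8–OMe. The C8a stereocentre of 13 is transient, formed as the racemate and destroyed on aromatisation, so no stereocontrol is required. Site selectivity of the oxidation rests on potentials: the trioxygenated phenol should be oxidised well below the trisubstituted prenyl alkene, the acylated and benzoylated ring B and the acyloxy-diketone, and the charge is limited to two electrons per molecule. Closure at C8a in preference to non-oxidative cyclodehydration through the phenol oxygen is secured by the neutral, lutidine-buffered medium at 0 °C, because the dehydration needs acid while the ring–chain tautomers of 11 drain through the easily oxidised open phenol. Competing addition of solvent methanol at C8a is held back by the intramolecularity of the enol and by diluting the methanol with acetonitrile, and the aromatisation is finished off-current so that 14, itself a 4-methoxyphenol, is not exposed to the anode.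

Step 9
Reactants: 14 2-[4-(benzoyloxy)-3-methoxyphenyl]-5-hydroxy-8-methoxy-7-(3-methylbut-2-enyloxy)-4-oxo-4H-chromen-3-yl benzoate
Product: 15 3,5-dihydroxy-2-(4-hydroxy-3-methoxyphenyl)-8-methoxy-7-(3-methylbut-2-enyloxy)-4H-chromen-4-one
Conditions: K2CO3 (3 equiv), MeOH (degassed), rt, Ar; then aq. HCl to pH 5
Reagents that add atoms: none
Why: Base-mediated transesterification (Zemplén-type methanolysis) of an enol benzoate and an aryl benzoate, both activated esters; the ethers and the chromone are stable to carbonate in methanol, and exclusion of air protects the flavonol anion.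

## Compound list

1 | benzene-1,2,4-triyl triacetate (1,2,4-triacetoxybenzene) | CC(=O)Oc1ccc(OC(C)=O)c(OC(C)=O)c1 | starting material
2 | 4-acetyl-5-hydroxy-1,2-phenylene diacetate (4,5-diacetoxy-2-hydroxyacetophenone) | CC(=O)c1cc(OC(C)=O)c(OC(C)=O)cc1O | intermediate (not isolated)
3 | 1-(2,4,5-trihydroxyphenyl)ethanone | CC(=O)c1cc(O)c(O)cc1O | intermediate
4 | 1-bromo-3-methylbut-2-ene | CC(C)=CCBr | starting material
5 | 1-[2,5-dihydroxy-4-(3-methylbut-2-enyloxy)phenyl]ethanone | CC(=O)c1cc(O)c(OCC=C(C)C)cc1O | intermediate
6 | 1-[2-hydroxy-5-methoxy-4-(3-methylbut-2-enyloxy)phenyl]ethanone | CC(=O)c1cc(OC)c(OCC=C(C)C)cc1O | intermediate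
7 | 4-hydroxy-3-methoxybenzoic acid (vanillic acid) | COc1cc(C(=O)O)ccc1O | starting material
8 | 4-(benzoyloxy)-3-methoxybenzoic acid | COc1cc(C(=O)O)ccc1OC(=O)c1ccccc1 | intermediate
9 | 2-acetyl-4-methoxy-5-(3-methylbut-2-enyloxy)phenyl 4-(benzoyloxy)-3-methoxybenzoate | CC(=O)c1cc(OC)c(OCC=C(C)C)cc1OC(=O)c1ccc(OC(=O)c2ccccc2)c(OC)c1 | intermediate
10 | 4-{3-[2-hydroxy-5-methoxy-4-(3-methylbut-2-enyloxy)phenyl]-3-oxopropanoyl}-2-methoxyphenyl benzoate | COc1cc(C(=O)CC(=O)c2ccc(OC(=O)c3ccccc3)c(OC)c2)c(O)cc1OCC=C(C)C | intermediate
11 | racemic 1-[2-hydroxy-5-methoxy-4-(3-methylbut-2-enyloxy)phenyl]-3-[4-(benzoyloxy)-3-methoxyphenyl]-1,3-dioxopropan-2-yl benzoate | COc1cc(C(=O)C(OC(=O)c2ccccc2)C(=O)c2ccc(OC(=O)c3ccccc3)c(OC)c2)c(O)cc1OCC=C(C)C | intermediate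
12 | racemic 1-[4-(benzoyloxy)-3-methoxyphenyl]-3-[3,3-dimethoxy-4-(3-methylbut-2-enyloxy)-6-oxocyclohexa-1,4-dien-1-yl]-1,3-dioxopropan-2-yl benzoate | COC1(OC)C=C(C(=O)C(OC(=O)c2ccccc2)C(=O)c2ccc(OC(=O)c3ccccc3)c(OC)c2)C(=O)C=C1OCC=C(C)C | intermediate (not isolated)
13 | racemic 2-[4-(benzoyloxy)-3-methoxyphenyl]-5-hydroxy-8,8-dimethoxy-7-(3-methylbut-2-enyloxy)-4-oxo-8,8a-dihydro-4H-chromen-3-yl benzoate | O=C1C(OC(=O)c2ccccc2)=C(c2ccc(OC(=O)c3ccccc3)c(OC)c2)OC2C1=C(O)C=C(OCC=C(C)C)C2(OC)OC | intermediate (not isolated)
14 | 2-[4-(benzoyloxy)-3-methoxyphenyl]-5-hydroxy-8-methoxy-7-(3-methylbut-2-enyloxy)-4-oxo-4H-chromen-3-yl benzoate | O=c1c(OC(=O)c2ccccc2)c(-c2ccc(OC(=O)c3ccccc3)c(OC)c2)oc2c(OC)c(OCC=C(C)C)cc(O)c12 | intermediate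
15 | 3,5-dihydroxy-2-(4-hydroxy-3-methoxyphenyl)-8-methoxy-7-(3-methylbut-2-enyloxy)-4H-chromen-4-one | COc1cc(-c2oc3c(OC)c(OCC=C(C)C)cc(O)c3c(=O)c2O)ccc1O | target

## Step count and least certain steps

Total: 9 steps. Longest linear sequence: 8 steps (steps 1–3 and 5–9); step 4 is a one-step side branch.

**Step 8 (key step, proposed new method).** Four things may go wrong.
- Solvent methanol may add at C8a faster than the tethered enol, because the doubly activated position is also open to the solvent.
- The product ring may be over-oxidised, since it is again a 4-methoxyphenol.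
- Ring C may close without oxidation, through the phenol oxygen with loss of water, if acid builds up at the anode.
- The benzoates may be methanolysed by methoxide formed at the cathode.

The fallback makes the same O1–C8a bond in separate operations of known type. It sets out from 11 and comes back at 14.
- PhI(OAc)2 in aqueous MeCN at 0 °C should demethylate the 4-methoxyphenol oxidatively to the acylquinone, racemic 1-[4-(benzoyloxy)-3-methoxyphenyl]-3-[4-(3-methylbut-2-enyloxy)-3,6-dioxocyclohexa-1,4-dien-1-yl]-1,3-dioxopropan-2-yl benzoate F1.
- 2-Acyl-1,4-benzoquinones are known to take up nucleophiles at the carbon flanked by the acyl group. NaOAc in CH2Cl2 should therefore add the enol oxygen and, after tautomerisation and a Na2S2O4 wash to reverse any redox exchange, give 2-[4-(benzoyloxy)-3-methoxyphenyl]-5,8-dihydroxy-7-(3-methylbut-2-enyloxy)-4-oxo-4H-chromen-3-yl benzoate F2.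
- Methylation of the non-chelated 8-OH (MeI, K2CO3, acetone, Ar) then gives 14.

**Step 7.** The peroxide may attack the electron-rich ring A phenol (ring oxidation or O-benzoylation) in competition with the diketonate. The product may also cyclise through the phenol and lose water on prolonged exposure to base. The fallback masks the phenol for the oxidation. It sets out from 10 and comes back at 11.
- Silylation (t-BuMe2SiCl, imidazole, DMF; aqueous work-up hydrolyses any enol silyl ether) should give 4-{3-[2-(tert-butyldimethylsilyloxy)-5-methoxy-4-(3-methylbut-2-enyloxy)phenyl]-3-oxopropanoyl}-2-methoxyphenyl benzoate F3.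
- Benzoyloxylation as in step 7 should give racemic 1-[2-(tert-butyldimethylsilyloxy)-5-methoxy-4-(3-methylbut-2-enyloxy)phenyl]-3-[4-(benzoyloxy)-3-methoxyphenyl]-1,3-dioxopropan-2-yl benzoate F4.
- Buffered fluoride (Bu4NF, AcOH, THF, 0 °C) then frees the phenol to give 11.

**Step 2.** Alkylation may be unselective between O4 and O5, may go twice, and the hydroquinone may be oxidised by air under base. All three follow from three free hydroxyls of similar reactivity on an electron-rich ring. The fallback buys the methyl ether in place, so that only one non-chelated hydroxyl is present at the alkylation. It sets out from 4 and comes back at 6, bypassing 5 and step 3.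
- 4-Methoxybenzene-1,3-diol F5 is C-acetylated para to its 3-hydroxyl (AcOH, BF3·OEt2, 90 °C; Friedel–Crafts acylation of a resorcinol) to give 1-(2,4-dihydroxy-5-methoxyphenyl)ethanone F6.
- F6 is alkylated with 4 (K2CO3, acetone, rt) at its only free hydroxyl to give 6.

**Step 6.** The ring B benzoate may be transferred or cleaved by the enolate or by the liberated ring A phenoxide, because it is an activated aryl ester in a strongly basic medium. The fallback replaces the strong-base acyl shift by a direct C-acylation under soft enolisation. It sets out from 6 and 8 and comes back at 10, bypassing 9.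
- 8 is converted with 1H-benzotriazole and SOCl2 (CH2Cl2, rt) into 4-(1H-benzotriazole-1-carbonyl)-2-methoxyphenyl benzoate F7.
- F7 acylates the ketone 6 with MgBr2·OEt2 and i-Pr2NEt in CH2Cl2 at rt. Whether the acyl group enters at carbon directly or by way of the phenol ester, the outcome is 10.

## Further compounds

F1 | step 8 | racemic 1-[4-(benzoyloxy)-3-methoxyphenyl]-3-[4-(3-methylbut-2-enyloxy)-3,6-dioxocyclohexa-1,4-dien-1-yl]-1,3-dioxopropan-2-yl benzoate | O=C1C=C(OCC=C(C)C)C(=O)C=C1C(=O)C(OC(=O)c1ccccc1)C(=O)c1ccc(OC(=O)c2ccccc2)c(OC)c1
F2 | step 8 | 2-[4-(benzoyloxy)-3-methoxyphenyl]-5,8-dihydroxy-7-(3-methylbut-2-enyloxy)-4-oxo-4H-chromen-3-yl benzoate | O=c1c(OC(=O)c2ccccc2)c(-c2ccc(OC(=O)c3ccccc3)c(OC)c2)oc2c(O)c(OCC=C(C)C)cc(O)c12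
F3 | step 7 | 4-{3-[2-(tert-butyldimethylsilyloxy)-5-methoxy-4-(3-methylbut-2-enyloxy)phenyl]-3-oxopropanoyl}-2-methoxyphenyl benzoate | COc1cc(C(=O)CC(=O)c2ccc(OC(=O)c3ccccc3)c(OC)c2)c(O[Si](C)(C)C(C)(C)C)cc1OCC=C(C)C
F4 | step 7 | racemic 1-[2-(tert-butyldimethylsilyloxy)-5-methoxy-4-(3-methylbut-2-enyloxy)phenyl]-3-[4-(benzoyloxy)-3-methoxyphenyl]-1,3-dioxopropan-2-yl benzoate | COc1cc(C(=O)C(OC(=O)c2ccccc2)C(=O)c2ccc(OC(=O)c3ccccc3)c(OC)c2)c(O[Si](C)(C)C(C)(C)C)cc1OCC=C(C)C
F5 | step 2 | 4-methoxybenzene-1,3-diol | COc1ccc(O)cc1O
F6 | step 2 | 1-(2,4-dihydroxy-5-methoxyphenyl)ethanone | CC(=O)c1cc(OC)c(O)cc1O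
F7 | step 6 | 4-(1H-benzotriazole-1-carbonyl)-2-methoxyphenyl benzoate | COc1cc(C(=O)n2nnc3ccccc32)ccc1OC(=O)c1ccccc1
A1 | alternative 1 | racemic 5,7-bis(benzyloxy)-2-[4-(benzyloxy)-3-methoxyphenyl]-8-methoxy-3-nitro-2H-chromene | [O-][N+](=O)C1=Cc2c(OCc3ccccc3)cc(OCc3ccccc3)c(OC)c2OC1c1ccc(OCc2ccccc2)c(OC)c1
A2 | alternative 1 | 4,6-bis(benzyloxy)-2-hydroxy-3-methoxybenzaldehyde | O=Cc1c(OCc2ccccc2)cc(OCc2ccccc2)c(OC)c1O
A3 | alternative 1 | (E)-1-(benzyloxy)-2-methoxy-4-(2-nitroethenyl)benzene | [O-][N+](=O)/C=C/c1ccc(OCc2ccccc2)c(OC)c1
A4 | alternative 2 | 3,5-bis(tert-butyldimethylsilyloxy)-2-[4-(tert-butyldimethylsilyloxy)-3-methoxyphenyl]-7-hydroxy-8-methoxy-4H-chromen-4-one | O=c1c(O[Si](C)(C)C(C)(C)C)c(-c2ccc(O[Si](C)(C)C(C)(C)C)c(OC)c2)oc2c(OC)c(O)cc(O[Si](C)(C)C(C)(C)C)c12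
A5 | alternative 2 | pentacarbonyl{[5-(tert-butyldimethylsilyloxy)-6-[4-(tert-butyldimethylsilyloxy)-3-methoxyphenyl]-3-[1-(tert-butyldimethylsilyloxy)ethenyl]-4-oxo-4H-pyran-2-yl](methoxy)methylidene}chromium | COC(=[Cr](=C=O)(=C=O)(=C=O)(=C=O)=C=O)c1oc(-c2ccc(O[Si](C)(C)C(C)(C)C)c(OC)c2)c(O[Si](C)(C)C(C)(C)C)c(=O)c1C(=C)O[Si](C)(C)C(C)(C)C
A6 | alternative 3 | 3,7-bis(benzyloxy)-2-[4-(benzyloxy)-3-methoxyphenyl]-5,8-dihydroxy-4H-chromen-4-one | O=c1c(OCc2ccccc2)c(-c2ccc(OCc3ccccc3)c(OC)c2)oc2c(O)c(OCc3ccccc3)cc(O)c12
A7 | alternative 3 | racemic 3-(benzyloxy)-4-{5-(benzyloxy)-6-[4-(benzyloxy)-3-methoxyphenyl]-4-oxo-4H-pyran-2-yl}-4-hydroxycyclobut-2-en-1-one | O=C1C=C(OCc2ccccc2)C1(O)c1cc(=O)c(OCc2ccccc2)c(-c2ccc(OCc3ccccc3)c(OC)c2)o1
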